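**Assumption:** the target has no stereocentre (it is achiral), so "single enantiomer" is taken to mean the single all-E isomer with the five defined (E)-trisubstituted alkenes.

## Retrosynthetic overview

1. Target ⇒ acetate cleavage and CAN oxidative demethylation of a pentasubstituted aryl acetate. No ring is constructed: the only ring is the benzene ring of the starting material, unveiled as the quinone at the end.
2. Aryl–C1′ bond ⇒ free 2,3,6-trimethoxy-5-methylphenol + all-E-hexaprenyl methyl carbonate, joined by a proposed Pd-catalysed para-selective C–H allylation (the new step).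
3. Phenol ⇒ 2,4,5-trimethoxytoluene by directed ortho-metalation/borylation/oxidation, which fixes which oxygen ends up as OH and which as OMe.
4. C30 chain ⇒ C15 + C15: (E,E)-farnesyl p-tolyl sulfone + ω-bromo-farnesyl TBS ether (sulfone alkylation, Pd/hydride desulfonylation). All E-alkenes come from (E,E)-farnesyl units or an E-selective SeO2 oxidation.

## Route

**Step 1**
Reactants: 1, 2,4,5-trimethoxybenzaldehyde
Product: 2, 2,4,5-trimethoxytoluene (1,2,4-trimethoxy-5-methylbenzene)
Conditions: H2 (4 atm), 10% Pd/C, AcOH, cat. HCl, rt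
Reagents that add atoms: none
Why: Benzylic hydrogenolysis of an electron-rich aryl aldehyde (through the benzyl alcohol) gives the methyl arene; no stereochemistry involved.

**Step 2**
Reactants: 2, 2,4,5-trimethoxytoluene
Product: 3, 2,3,6-trimethoxy-5-methylphenol
Conditions: n-BuLi, TMEDA, THF, 0 °C; B(OMe)3, −78 °C → rt; then AcOH, 30% H2O2, 0 °C
Reagents that add atoms: hydrogen peroxide, OO (supplies the phenolic O)
Why: Directed ortho-metalation takes place at the C–H flanked by two OMe groups, and borylation/oxidation converts the aryllithium to the phenol, placing the future 3-OH between the future 2-OMe and the future C4 carbonyl.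

**Step 3**
Reactants: 4, (2E,6E)-farnesol
Product: 5, (2E,6E)-farnesyl tert-butyldimethylsilyl ether
Conditions: TBSCl, imidazole, DMF, rt
Reagents that add atoms: tert-butyldimethylsilyl chloride, CC(C)(C)[Si](C)(C)Cl
Why: Standard silylation of a primary alcohol; the allylic silyl ether is inert to the later sulfone anion and Pd/hydride steps.

**Step 4**
Reactants: 5, farnesyl TBS ether
Product: 6, (2E,6E,10E)-12-(tert-butyldimethylsilyloxy)-2,6,10-trimethyldodeca-2,6,10-trien-1-ol
Conditions: SeO2 (0.3 equiv), t-BuOOH, salicylic acid (cat.), CH2Cl2, 0 °C → rt; then NaBH4, MeOH, 0 °C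
Reagents that add atoms: selenium dioxide, O=[Se]=O, with tert-butyl hydroperoxide, CC(C)(C)OO (one O atom)
Why: Sharpless SeO2/TBHP allylic oxidation (ene then [2,3]-sigmatropic shift) selects the (E)-methyl of the terminal, most electron-rich alkene and gives the (E)-allylic alcohol; NaBH4 returns any over-oxidised enal.

**Step 5**
Reactants: 6, ω-hydroxy farnesyl TBS ether
Product: 7, (2E,6E,10E)-12-bromo-3,7,11-trimethyldodeca-2,6,10-trien-1-yl TBS ether
Conditions: MsCl, Et3N, CH2Cl2, −40 °C; then LiBr, THF, 0 °C
Reagents that add atoms: lithium bromide, [Li+].[Br-]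
Why: Mesylation followed by SN2 displacement with bromide at a primary allylic carbon keeps the alkene position and E geometry.

**Step 6**
Reactants: 8, (2E,6E)-farnesyl bromide
Product: 9, (2E,6E)-farnesyl p-tolyl sulfone
Conditions: TolSO2Na, DMF, rt
Reagents that add atoms: sodium p-toluenesulfinate, Cc1ccc(cc1)S(=O)[O-].[Na+]
Why: S-alkylation of the sulfinate by SN2 at the primary allylic bromide retains the 2E alkene.

**Step 7**
Reactants: 9, farnesyl p-tolyl sulfone; 7, ω-bromo farnesyl TBS ether
Product: 10, TBS ether of (2E,6E,10E,14E,18E)-3,7,11,15,19,23-hexamethyl-13-(p-tolylsulfonyl)tetracosa-2,6,10,14,18,22-hexaen-1-ol (racemic at C13; this centre is removed in step 8)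
Conditions: n-BuLi (1.05 equiv), THF/DMPU, −78 °C; then 7, −78 → −20 °C
Reagents that add atoms: none
Why: Biellmann-type α-alkylation of the allylic sulfonyl carbanion with a primary allylic bromide forms the C12–C13 bond head-to-tail without touching any alkene geometry.

**Step 8**
Reactants: 10, C30 sulfone TBS ether
Product: 11, (2E,6E,10E,14E,18E)-hexaprenyl TBS ether
Conditions: PdCl2(dppp) (5 mol%), LiEt3BH, THF, 0 °C
Reagents that add atoms: none
Why: Pd-catalysed reductive desulfonylation: the allylic sulfone ionises to a π-allyl and hydride attacks the less hindered secondary terminus (C13), so the C14=C15 alkene stays in place and stays E.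

**Step 9**
Reactants: 11, hexaprenyl TBS ether
Product: 12, (2E,6E,10E,14E,18E)-3,7,11,15,19,23-hexamethyltetracosa-2,6,10,14,18,22-hexaen-1-ol (all-E-hexaprenol)
Conditions: TBAF, THF, rt
Reagents that add atoms: none
Why: Fluoride desilylation under neutral conditions that do not affect the polyene.

**Step 10**
Reactants: 12, all-E-hexaprenol
Product: 13, all-E-hexaprenyl methyl carbonate
Conditions: ClCO2Me, pyridine, CH2Cl2, 0 °C
Reagents that add atoms: methyl chloroformate, COC(Cl)=O
Why: Acylation of the primary allylic alcohol gives a carbonate that ionises to a π-allyl under neutral conditions and generates its own base (methoxide) on decarboxylation.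

**Step 11 (proposed new transformation)**
Reactants: 3, 2,3,6-trimethoxy-5-methylphenol (1.3 equiv); 13, hexaprenyl methyl carbonate
Product: 14, 4-[(2E,6E,10E,14E,18E)-3,7,11,15,19,23-hexamethyltetracosa-2,6,10,14,18,22-hexaen-1-yl]-2,3,6-trimethoxy-5-methylphenol
Conditions: Pd2(dba)3·CHCl3 (2.5 mol%), DPEphos (6 mol%), toluene/t-AmOH (5:1), 60 °C, Ar (−CO2, −MeOH)
Reagents that add atoms: none
Why: Proposed new method: Pd-catalysed decarboxylative para-selective C–H allylation of an ortho,ortho′-blocked free phenol with a polyprenyl carbonate. Pd(0) ionises 13 to an (E)-3,3-disubstituted π-allyl and methoxide, which deprotonates 3; O-allylation is fast but reversible because the aryl ether is re-ionised by Pd(0). The only irreversible exit is attack of the phenoxide para carbon (the sole ring C–H, both ortho positions carrying OMe) on the unhindered C1′ terminus, followed by dienone-to-phenol tautomerisation. The 2′E geometry should survive because syn/anti exchange would require an η1-tertiary Pd species. The closest known reaction types are Tsuji–Trost O-allylation of phenols, Pd-mediated O→C allyl migration/C-allylation of naphthols and polyphenols, and the thermal para-Claisen rearrangement.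

**Step 12**
Reactants: 14, hexaprenyl phenol
Product: 15, 4-(all-E-hexaprenyl)-2,3,6-trimethoxy-5-methylphenyl acetate
Conditions: Ac2O, pyridine, DMAP (cat.), CH2Cl2, rt
Reagents that add atoms: acetic anhydride, CC(=O)OC(C)=O
Why: Acetylation masks the phenol so that the next oxidation goes through the para-dimethoxy pair and not through phenol/quinone-methide pathways.

**Step 13**
Reactants: 15, aryl acetate
Product: 16, 3-acetoxy-2-methoxy-5-methyl-6-(all-E-hexaprenyl)-1,4-benzoquinone
Conditions: CAN (2.7 equiv), MeCN/CH2Cl2/H2O, 0 °C, 20 min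
Reagents that add atoms: water, O (supplies the two quinone oxygens by ipso attack; the two O-methyl groups leave as methanol)
Why: CAN oxidative demethylation of the only para-dimethoxy pair (flanking the methyl/prenyl carbons) gives the p-quinone; the arene is oxidised well below the isolated trisubstituted alkenes, as in ubiquinone syntheses.

**Step 14**
Reactants: 16, acetoxyquinone
Product: 17, 3-demethylubiquinone-6 (3-hydroxy-2-methoxy-5-methyl-6-(all-E-hexaprenyl)-1,4-benzoquinone)
Conditions: K2CO3 (1.2 equiv), MeOH/THF, 0 °C, 15 min, Ar; then pH 4 citrate buffer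
Reagents that add atoms: none
Why: The quinone enol acetate is a vinylogous anhydride and is cleaved by mild methanolysis at the acyl carbon; the resulting hydroxyquinone anion is not very electrophilic, and the short, cold, buffered work-up limits chromenol formation.

## Compound list

1 | 2,4,5-trimethoxybenzaldehyde | COc1cc(OC)c(C=O)cc1OC | starting material
2 | 2,4,5-trimethoxytoluene | COc1cc(OC)c(C)cc1OC | intermediate (also purchasable)
3 | 2,3,6-trimethoxy-5-methylphenol | COc1c(O)c(OC)c(C)cc1OC | intermediate
4 | (2E,6E)-farnesol | OC/C=C(\C)CC/C=C(\C)CCC=C(C)C | starting material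
5 | (2E,6E)-farnesyl TBS ether | CC(C)(C)[Si](C)(C)OC/C=C(\C)CC/C=C(\C)CCC=C(C)C | intermediate
6 | (2E,6E,10E)-12-(TBS-oxy)-2,6,10-trimethyldodeca-2,6,10-trien-1-ol | CC(C)(C)[Si](C)(C)OC/C=C(\C)CC/C=C(\C)CC/C=C(\C)CO | intermediate
7 | (2E,6E,10E)-12-bromo-3,7,11-trimethyldodeca-2,6,10-trien-1-yl TBS ether | CC(C)(C)[Si](C)(C)OC/C=C(\C)CC/C=C(\C)CC/C=C(\C)CBr | intermediate
8 | (2E,6E)-farnesyl bromide | BrC/C=C(\C)CC/C=C(\C)CCC=C(C)C | starting material
9 | (2E,6E)-farnesyl p-tolyl sulfone | Cc1ccc(cc1)S(=O)(=O)C/C=C(\C)CC/C=C(\C)CCC=C(C)C | intermediate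
10 | TBS ether of 13-(p-tolylsulfonyl)-all-E-hexaprenol (racemic at C13) | CC(C)(C)[Si](C)(C)OC/C=C(\C)CC/C=C(\C)CC/C=C(\C)CC(S(=O)(=O)c1ccc(C)cc1)/C=C(\C)CC/C=C(\C)CCC=C(C)C | intermediate
11 | all-E-hexaprenyl TBS ether | CC(C)(C)[Si](C)(C)OC/C=C(\C)CC/C=C(\C)CC/C=C(\C)CC/C=C(\C)CC/C=C(\C)CCC=C(C)C | intermediate
12 | all-E-hexaprenol | OC/C=C(\C)CC/C=C(\C)CC/C=C(\C)CC/C=C(\C)CC/C=C(\C)CCC=C(C)C | intermediate
13 | all-E-hexaprenyl methyl carbonate | COC(=O)OC/C=C(\C)CC/C=C(\C)CC/C=C(\C)CC/C=C(\C)CC/C=C(\C)CCC=C(C)C | intermediate
14 | 4-(all-E-hexaprenyl)-2,3,6-trimethoxy-5-methylphenol | COc1c(O)c(OC)c(C)c(C/C=C(\C)CC/C=C(\C)CC/C=C(\C)CC/C=C(\C)CC/C=C(\C)CCC=C(C)C)c1OC | intermediate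
15 | 4-(all-E-hexaprenyl)-2,3,6-trimethoxy-5-methylphenyl acetate | COc1c(OC(C)=O)c(OC)c(C)c(C/C=C(\C)CC/C=C(\C)CC/C=C(\C)CC/C=C(\C)CC/C=C(\C)CCC=C(C)C)c1OC | intermediate
16 | 3-acetoxy-2-methoxy-5-methyl-6-(all-E-hexaprenyl)-1,4-benzoquinone | COC1=C(OC(C)=O)C(=O)C(C)=C(C/C=C(\C)CC/C=C(\C)CC/C=C(\C)CC/C=C(\C)CC/C=C(\C)CCC=C(C)C)C1=O | intermediate
17 | 3-demethylubiquinone-6 | COC1=C(O)C(=O)C(C)=C(C/C=C(\C)CC/C=C(\C)CC/C=C(\C)CC/C=C(\C)CC/C=C(\C)CCC=C(C)C)C1=O | target

## Summary

Total steps: 14.
Longest linear sequence: 11 steps (4 → 5 → 6 → 7 → 10 → 11 → 12 → 13 → 14 → 15 → 16 → 17).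

Three steps most likely to fail:

1. **Step 11 (proposed new para-C–H allylation).** Risks are stalling at the O-hexaprenyl ether, β-hydride elimination to the triene, and partial loss of 2′E or linear selectivity. Fallback with known chemistry: protect 3 as its MOM ether, brominate the single free position with NBS, do Br–Li exchange (n-BuLi, −78 °C), transmetalate to the arylcopper (CuBr·SMe2), and alkylate by SN2 with hexaprenyl bromide (from 12 and PBr3). Remove MOM with mild acid to rejoin at 14.

2. **Step 4 (SeO2 allylic oxidation).** Risks are modest yield, internal-methyl oxidation and over-oxidation. Fallback: replace C–H oxidation with a terminal-alkene degradation and rebuild. Make the terminal bromohydrin (NBS, aqueous THF), close to the epoxide (K2CO3), cleave with HIO4 to the trisnor aldehyde, run an E-selective stabilised Wittig with Ph3P=C(CH3)CHO, and reduce with NaBH4 to the same alcohol 6.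

3. **Step 13 (CAN oxidation in the presence of the hexaene).** Risks are ortho-quinone formation and chain oxidation. Fallback: oxidise before the chain is present. Acetylate 3 and treat with CAN to get 3-acetoxy-2-methoxy-5-methyl-1,4-benzoquinone, then attach the chain at the only quinone C–H by BF3·OEt2-mediated allylation with hexaprenyl(tributyl)stannane, re-oxidise the hydroquinone with Ag2O, and deacetylate as in step 14.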